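**Retrosynthetic overview**
- The target is opened back to a doubly linked (2→O→7, 4→8) bicyclic ketal. Reductive cleavage of the ketal C2–O7 bond with hydride returned to the same face sets C2 and gives the 2,4-trans upper flavan.
- The ketal comes from a dearomatising C4-arylation of the 4',7-dihydroxyflavylium cation by C8 of unprotected (−)-epigallocatechin under chiral phosphate control, which sets C4. Ketalisation follows in the same flask.
- The flavylium salt comes from 2,4-dihydroxybenzaldehyde and 4'-hydroxyacetophenone by acid condensation.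
- Ring order: aromatic pyrylium ring C of the upper unit, then its dearomatised 4H-chromene, then the bridged ketal ring, then opening to the upper chroman. The lower unit's rings are bought intact.

Assumption: the target is (2S)-4',7-dihydroxyflavan-(4β→8)-(−)-epigallocatechin, upper unit (2S,4R), lower unit (2R,3R), and (−)-epigallocatechin is bought.
Assumption: the phosphoric acid enantiomer in step 2 is the one that delivers ketal 8; its sense of induction must be checked on the first run, since the nucleophile itself imposes little facial bias.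

**Step 1**
Reactants: 1 2,4-dihydroxybenzaldehyde; 2 4'-hydroxyacetophenone
Product: 4 4',7-dihydroxyflavylium chloride (7-hydroxy-2-(4-hydroxyphenyl)chromenylium chloride), via chalcone 3 (not isolated)
Conditions: HCl (g), EtOAc, 0 °C to rt, 48 h; filter the red chloride
Reagents that add atoms: hydrogen chloride, Cl
Why: Acid-catalysed Claisen–Schmidt aldol condensation gives the 2-hydroxychalcone, whose phenol closes onto the protonated ketone and loses water to aromatise to the benzopyrylium salt, which precipitates as the chloride; no stereocentre is formed.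

**Step 2**
Reactants: 4 4',7-dihydroxyflavylium chloride; 5 (−)-epigallocatechin
Product: 8 bicyclic ketal 4',7-dihydroxyflavan-(2β→O→7, 4β→8)-(−)-epigallocatechin (2,8-dioxabicyclo[3.3.1]nonane core; ketal carbon C2 is R and bears the 4-hydroxyphenyl group; bridgehead C4 is R and is bonded to C8 of the (2R,3R) lower unit, whose O7 is the second ketal oxygen), via anhydrobase 6 (not isolated), via flav-2-ene adduct 7 (not isolated)
Conditions: 5 (1.5 equiv), NaHCO3 (1.0 equiv), TRIP [3,3'-bis(2,4,6-triisopropylphenyl)-1,1'-binaphthyl-2,2'-diyl hydrogen phosphate] (10 mol %; enantiomer chosen for the (4R)-adduct 7), MgSO4, EtOAc–THF 4:1, 0 °C to rt, argon, dark, 24 h; Sephadex LH-20 then reversed-phase chromatography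
Reagents that add atoms: none
Why: Proposed new method: NaHCO3 removes HCl from 4 to give the neutral quinone-methide-like anhydrobase 6, which the chiral phosphoric acid re-protonates to a flavylium–chiral phosphate contact ion pair, so that C8 of 5 (the usual site of attack of flavan-3-ols on benzylic cations) adds to one face of C4 of the pyrylium ring in a dearomatising Friedel–Crafts addition that sets C4 as R, after which the 7-OH of the new aryl group adds to the acid-activated enol ether of 7 from the only face it can reach and fixes the ketal carbon C2 as R; the closest known reactions are the uncatalysed coupling of flavylium salts with flavan-3-ols to bicyclic ketals and chiral-phosphate-controlled additions of phenols to flavylium and para-quinone methide electrophiles.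

**Step 3**
Reactants: 8 bicyclic ketal
Product: 11 (2R,3R)-8-[(2S,4R)-7-hydroxy-2-(4-hydroxyphenyl)-3,4-dihydro-2H-chromen-4-yl]-2-(3,4,5-trihydroxyphenyl)-3,4-dihydro-2H-chromene-3,5,7-triol (target), via heptakis-TMS ketal 9 (not isolated), via heptakis-TMS flavan 10 (not isolated)
Conditions: (Me3Si)2NH (6 equiv), Me3SiCl (cat.), MeCN, 60 °C, then evaporate; iBu2AlH (3 equiv), CH2Cl2, −78 to −20 °C; MeOH, then 0.5 M aq. HCl–THF, rt
Reagents that add atoms: none
Why: Proposed new method: after transient O-silylation, iBu2AlH coordinates a ketal oxygen and ionises the C2–O bond to a tight oxocarbenium–aryloxyaluminate pair that returns its hydride to the same face of C2 (reductive acetal cleavage with retention), the C2–O7 bond to the phloroglucinol-type ring being expected to break in preference because that aryloxide is the better leaving group and the resorcinol-type O1 the better donor, so that hydrogen enters C2 syn to the C4 aryl group and gives the 2,4-trans (2S,4R) flavan; the closest known reaction is the retentive cleavage of chiral and bicyclic acetals by aluminium hydrides.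

**Compound list**
1 | 2,4-dihydroxybenzaldehyde | O=Cc1ccc(O)cc1O | starting material
2 | 4'-hydroxyacetophenone | CC(=O)c1ccc(O)cc1 | starting material
3 | (E)-3-(2,4-dihydroxyphenyl)-1-(4-hydroxyphenyl)prop-2-en-1-one (2-hydroxychalcone) | O=C(/C=C/c1ccc(O)cc1O)c1ccc(O)cc1 | intermediate
4 | 4',7-dihydroxyflavylium chloride | [Cl-].Oc1ccc(-c2ccc3ccc(O)cc3[o+]2)cc1 | intermediate
5 | (−)-epigallocatechin, (2R,3R) | Oc1cc(O)c2c(c1)O[C@H](c1cc(O)c(O)c(O)c1)[C@H](O)C2 | starting material
6 | 2-(4-hydroxyphenyl)-7H-chromen-7-one (quinoidal anhydrobase) | O=C1C=CC2=CC=C(c3ccc(O)cc3)OC2=C1 | intermediate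
7 | (4R)-4-[(2R,3R)-epigallocatechin-8-yl]-2-(4-hydroxyphenyl)-4H-chromen-7-ol (flav-2-ene adduct) | Oc1ccc(C2=C[C@@H](c3c(O)cc(O)c4c3O[C@H](c3cc(O)c(O)c(O)c3)[C@H](O)C4)c3ccc(O)cc3O2)cc1 | intermediate
8 | bicyclic ketal, upper C2 (R) and C4 (R), lower (2R,3R) | Oc1ccc([C@@]23C[C@@H](c4c(O2)cc(O)c5c4O[C@H](c4cc(O)c(O)c(O)c4)[C@H](O)C5)c4ccc(O)cc4O3)cc1 | intermediate
9 | heptakis(trimethylsilyl) ether of 8 (all seven OH groups) | C[Si](C)(C)Oc1ccc([C@@]23C[C@@H](c4c(O2)cc(O[Si](C)(C)C)c5c4O[C@H](c4cc(O[Si](C)(C)C)c(O[Si](C)(C)C)c(O[Si](C)(C)C)c4)[C@H](O[Si](C)(C)C)C5)c4ccc(O[Si](C)(C)C)cc4O3)cc1 | intermediate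
10 | heptakis(trimethylsilyl) ether of 11 with the lower-unit 7-OH free (the phenol after the MeOH quench) | C[Si](C)(C)Oc1ccc([C@@H]2C[C@@H](c3c(O)cc(O[Si](C)(C)C)c4c3O[C@H](c3cc(O[Si](C)(C)C)c(O[Si](C)(C)C)c(O[Si](C)(C)C)c3)[C@H](O[Si](C)(C)C)C4)c3ccc(O[Si](C)(C)C)cc3O2)cc1 | intermediate
11 | (2S)-4',7-dihydroxyflavan-(4β→8)-(−)-epigallocatechin, upper (2S,4R), lower (2R,3R) | Oc1ccc([C@@H]2C[C@@H](c3c(O)cc(O)c4c3O[C@H](c3cc(O)c(O)c(O)c3)[C@H](O)C4)c3ccc(O)cc3O2)cc1 | target

**Step count**
Total steps: 3. Longest linear sequence: 3 steps.

**Steps most likely to fail**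

Step 3 is the most exposed. The two ketal C–O bonds are electronically close, so cleavage of C2–O1 would give the regioisomeric pyranochromene, and hydride delivered from outside the ion pair would give the 2,4-cis epimer. The fallback sets out from 5 and moves stereocontrol to a C2 centre taken from the chiral pool. Purchased (2S)-liquiritigenin (O=C1C[C@@H](c2ccc(O)cc2)Oc2cc(O)ccc12) is reduced with NaBH4 in EtOH at 0 °C to (2S,4S)-2-(4-hydroxyphenyl)-3,4-dihydro-2H-chromene-4,7-diol F1. F1 is ionised in 0.1 M HCl in MeOH at rt in the presence of 5 (4 equiv). The C4 cation, stabilised by the 7-OH as a para-quinone methide, is attacked by C8 of 5 anti to the 2-aryl group. This gives the 2,4-trans flavan with unambiguous constitution and comes back to the route at 11.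

Step 2 is next. Chiral-anion control may be weak in the polar medium needed to dissolve 5, and attack through C6 or double arylation may compete. The fallback sets out from 4 and replaces the cationic aromatic electrophile by a neutral enone under hydrogen-bond catalysis. Compound 4 is kept in sodium acetate buffer (pH 5.5, water–MeOH, 40 °C, dark) until it has relaxed to the ring-opened chalcone 3, which is isolated this time. Chalcone 3 and 5 are combined with a quinine-derived bifunctional squaramide (10 mol %) in THF. The squaramide binds the enone and the quinuclidine activates the phenol for an enantioselective Friedel–Crafts-type Michael addition of C8 to the β-carbon. This gives (3R)-3-(2,4-dihydroxyphenyl)-1-(4-hydroxyphenyl)-3-[(2R,3R)-3,5,7-trihydroxy-2-(3,4,5-trihydroxyphenyl)-3,4-dihydro-2H-chromen-8-yl]propan-1-one F2. Catalytic p-toluenesulfonic acid then closes both ortho phenols onto the ketone, and the route is rejoined at 8.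

Step 1 is the least exposed. The electron-rich aldehyde may condense sluggishly or oligomerise. The fallback sets out from 2 and builds the pyrylium ring from the other side. Compound 2 is formylated with NaH and ethyl formate in THF to 3-(4-hydroxyphenyl)-3-oxopropanal F3. F3 is condensed with resorcinol in acetic acid saturated with HCl. The aldehyde carbon alkylates C4 of resorcinol and the neighbouring OH closes onto the ketone with loss of water. The route is rejoined at 4.

**Further compounds**
F1 | step 3 | (2S,4S)-2-(4-hydroxyphenyl)-3,4-dihydro-2H-chromene-4,7-diol | Oc1ccc([C@@H]2C[C@H](O)c3ccc(O)cc3O2)cc1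
F2 | step 2 | (3R)-3-(2,4-dihydroxyphenyl)-1-(4-hydroxyphenyl)-3-[(2R,3R)-3,5,7-trihydroxy-2-(3,4,5-trihydroxyphenyl)-3,4-dihydro-2H-chromen-8-yl]propan-1-one | O=C(c1ccc(O)cc1)C[C@@H](c1c(O)cc(O)c2c1O[C@H](c1cc(O)c(O)c(O)c1)[C@H](O)C2)c1ccc(O)cc1O
F3 | step 1 | 3-(4-hydroxyphenyl)-3-oxopropanal | O=CCC(=O)c1ccc(O)cc1
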